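**Retrosynthetic overview**
1. The target comes from a bis(α-aryloxy ketone). Chelation-controlled reduction sets both arm carbinols. Double SN2 with inversion of the core bis-phenoxide on a D-lactate-derived α-tosyloxy ketone makes both arm C–O bonds.
2. The oxolane is the only ring that is built, since all four arenes are bought. It comes from a cyclic ketal and its oxocarbenium ion: ketal equilibration sets C8′ and hydride delivery sets C7′.
3. The ketal comes from a γ-hydroxy ketone, made by Felkin–Anh addition of an aryltitanium reagent to a γ-keto aldehyde (sets C7).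
4. Key disconnection, C8–C8′: two carbonyl α-carbons are joined. Propanal is turned into an electrophilic enamine radical cation (an enolonium equivalent on a chiral imidazolidinone, which sets C8) and is trapped by the silyl enol ether of propiovanillone.

Assumption: the SMILES is taken literally, so the oxolane is (2S,3R,4R,5R) = 2,3-cis-3,4-trans-4,5-trans and both arms are (1R,2S) = erythro; locants used are C7(S)/C8(R) for the cis aryl/methyl pair, C8′(R)/C7′(R) for the trans pair, and C7″(R)/C8″(S) for the arm carbinol/ether carbons.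

**Step 1**
Reactants: 1 1-(4-hydroxy-3-methoxyphenyl)propan-1-one (propiovanillone)
Product: 2 (Z)-tert-butyl{4-[1-(tert-butyldimethylsilyloxy)prop-1-en-1-yl]-2-methoxyphenoxy}dimethylsilane
Conditions: TBSOTf (2.3 equiv), Et3N (3 equiv), CH2Cl2, 0 → 23 °C
Reagents that add atoms: tert-butyldimethylsilyl trifluoromethanesulfonate (TBSOTf), CC(C)(C)[Si](C)(C)OS(=O)(=O)C(F)(F)F
Why: Soft enolisation with a silyl triflate and an amine base (silyl enol ether formation) also silylates the phenol in the same operation, and the Z enol ether is favoured because it avoids allylic strain between the aryl and methyl groups; no stereocentre is created.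

**Step 2**
Reactants: 2 (Z)-bis-silyl enol ether (1.5 equiv); 3 propanal
Product: 4 (2R)-4-[4-(tert-butyldimethylsilyloxy)-3-methoxyphenyl]-2,3-dimethyl-4-oxobutanal as a mixture of C3 epimers
Conditions: (2S,5S)-5-benzyl-2-tert-butyl-3-methylimidazolidin-4-one·CF3CO2H (20 mol %), (NH4)2Ce(NO3)6 (2.2 equiv), 2,6-di-tert-butylpyridine (2 equiv), H2O (2 equiv), DME, −20 °C, 24 h
Reagents that add atoms: none
Why: Proposed new method: this extends organo-SOMO catalysis (the enantioselective α-enolation of aldehydes with terminal aryl enolsilanes is the closest known reaction type) to a β-methyl enolsilane; tetravalent cerium oxidises the transient (E)-enamine of 3 (far easier to oxidise than 2) to a 3π-electron radical cation in which the normally nucleophilic α-carbon is electrophilic (an enolonium equivalent), the nucleophilic carbon of 2 attacks its open Si face because the benzyl group of the catalyst covers the Re face, and a second oxidation, loss of the silyl group to water and iminium hydrolysis release the 1,4-dicarbonyl, so C8 is set as R by the catalyst while C8′ arises from an open transition state as an epimer mixture that is corrected in step 5.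

**Step 3**
Reactants: 5 4-bromo-2-methoxyphenol
Product: 6 (4-bromo-2-methoxyphenoxy)(tert-butyl)dimethylsilane
Conditions: TBSCl, imidazole, DMF, 23 °C
Reagents that add atoms: tert-butyldimethylsilyl chloride (TBSCl), CC(C)(C)[Si](C)(C)Cl
Why: Imidazole-promoted O-silylation (silyl ether protection) masks the phenol so that the bromide can be metalated; no stereocentre is created.

**Step 4**
Reactants: 6 (4-bromo-2-methoxyphenoxy)(tert-butyl)dimethylsilane; 4 γ-keto aldehyde
Product: 9 (3R,4S)-1,4-bis[4-(tert-butyldimethylsilyloxy)-3-methoxyphenyl]-4-hydroxy-2,3-dimethylbutan-1-one as a mixture of C2 epimers, via aryllithium 7 (not isolated), via aryltitanium triisopropoxide 8 (not isolated)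
Conditions: 6, n-BuLi, THF, −78 °C; ClTi(OiPr)3, −78 → −40 °C; 4, −78 → −30 °C; aq NH4Cl
Reagents that add atoms: none
Why: Bromine–lithium exchange followed by transmetalation gives a weakly basic aryltitanium reagent that adds to the aldehyde much faster than to the aryl ketone and does not enolise C8 (chemoselective organotitanium carbonyl addition), and attack anti to the large CH(CH3)C(O)Ar group along the Felkin–Anh trajectory sets C7 as S, syn to the C8 methyl group.

**Step 5**
Reactants: 9 γ-hydroxy ketone (C8′ epimer mixture)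
Product: 13 (2S,3R,4R,5R)-2,5-bis[4-(tert-butyldimethylsilyloxy)-3-methoxyphenyl]-3,4-dimethyloxolane, via dihydrofuran 10 (not isolated), via methyl ketal 11 (not isolated), via oxocarbenium ion 12 (not isolated)
Conditions: PPTS (10 mol %), HC(OMe)3 (3 equiv), MeOH, 40 °C, 12 h; Et3N (15 mol %), evaporate; Et3SiH (5 equiv), BF3·OEt2 (2.5 equiv), CH2Cl2, −78 °C, 1 h
Reagents that add atoms: none
Why: Pyridinium-buffered ketalisation closes the oxolane and, because ketal 11, oxocarbenium ion 12 and enol ether 10 interconvert under these conditions while the C7–O bond is not ionised, both C8′ epimers drain into the more stable ketal with the two methyl groups trans (C8′ = R, thermodynamic control); BF3·OEt2 then regenerates 12 at −78 °C and Et3SiH transfers hydride (ionic silane reduction of a ketal, inside attack on the envelope) to the face opposite the C8 methyl and C7 aryl groups, which sets C7′ as R with its aryl group trans to the C8′ methyl and cis to the C7 aryl.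

**Step 6**
Reactants: 14 methyl (2R)-2-hydroxypropanoate (methyl D-lactate); 15 4-bromo-1,2-dimethoxybenzene
Product: 18 (2R)-1-(3,4-dimethoxyphenyl)-2-hydroxypropan-1-one, via Weinreb amide 16 (not isolated), via arylmagnesium bromide 17 (not isolated)
Conditions: 14, MeNH(OMe)·HCl (1.2 equiv), iPrMgCl (3.5 equiv), THF, −20 → 0 °C; then 17 (from 15, Mg, THF; 1.5 equiv), 0 → 23 °C; aq NH4Cl
Reagents that add atoms: none
Why: The chloromagnesium amide converts the ester into Weinreb amide 16, whose stable magnesium chelate with 17 collapses to the ketone only on quench (Weinreb ketone synthesis), and the lactate stereocentre is retained because no bond to it is touched and the neighbouring alkoxide suppresses enolisation.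

**Step 7**
Reactants: 18 (2R)-1-(3,4-dimethoxyphenyl)-2-hydroxypropan-1-one
Product: 19 (2R)-1-(3,4-dimethoxyphenyl)-1-oxopropan-2-yl 4-methylbenzenesulfonate
Conditions: TsCl, Et3N, DMAP (cat.), CH2Cl2, 0 °C
Reagents that add atoms: 4-methylbenzenesulfonyl chloride (TsCl), Cc1ccc(cc1)S(=O)(=O)Cl
Why: O-Sulfonylation forms only the O–S bond, so the R configuration is retained, and the released sulfonate is too poor a nucleophile to racemise the electrophile by self-exchange as a halide would.

**Step 8**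
Reactants: 13 bis-silyl oxolane; 19 (R)-α-tosyloxy ketone (2.3 equiv)
Product: 21 (2S,2′S)-2,2′-{[(2S,3R,4R,5R)-3,4-dimethyloxolane-2,5-diyl]bis[(2-methoxy-4,1-phenylene)oxy]}bis[1-(3,4-dimethoxyphenyl)propan-1-one], via bis(tetrabutylammonium) bisphenoxide 20 (not isolated)
Conditions: 13, Bu4NF (2.0 equiv, 1 M in THF), THF, 0 °C, 20 min; then 19, 0 → 23 °C
Reagents that add atoms: none
Why: Fluoride cleaves both aryl silyl ethers to the naked phenoxide 20, which displaces the carbonyl-activated secondary tosylate twice by SN2 (Williamson-type ether synthesis) with inversion, R in 19 becoming S at both C8″ centres, and since the only base present is consumed by the alkylation itself the acidic α-hydrogens are not equilibrated.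

**Step 9**
Reactants: 21 bis(α-aryloxy ketone)
Product: 22 (1R,2S)-1-(3,4-dimethoxyphenyl)-2-[4-[(2S,3R,4R,5R)-5-[4-[(1R,2S)-1-(3,4-dimethoxyphenyl)-1-hydroxypropan-2-yl]oxy-3-methoxyphenyl]-3,4-dimethyloxolan-2-yl]-2-methoxyphenoxy]propan-1-ol (target)
Conditions: Zn(BH4)2, Et2O–CH2Cl2, −40 → 0 °C; aq NH4Cl
Reagents that add atoms: none
Why: Divalent zinc bridges the ketone oxygen and the α-aryloxy oxygen (chelation-controlled hydride reduction, Cram chelate model), so hydride enters from the face that carries the C8″ hydrogen and each (S)-C8″ induces (R)-C7″, giving the erythro arm twice.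

**Compound list**
1 | 1-(4-hydroxy-3-methoxyphenyl)propan-1-one | CCC(=O)c1ccc(O)c(OC)c1 | starting material
2 | (Z)-tert-butyl{4-[1-(tert-butyldimethylsilyloxy)prop-1-en-1-yl]-2-methoxyphenoxy}dimethylsilane | C/C=C(\O[Si](C)(C)C(C)(C)C)c1ccc(O[Si](C)(C)C(C)(C)C)c(OC)c1 | intermediate
3 | propanal | CCC=O | starting material
4 | (2R)-4-[4-(tert-butyldimethylsilyloxy)-3-methoxyphenyl]-2,3-dimethyl-4-oxobutanal (C3 epimers) | O=C[C@H](C)C(C)C(=O)c1ccc(O[Si](C)(C)C(C)(C)C)c(OC)c1 | intermediate
5 | 4-bromo-2-methoxyphenol | COc1cc(Br)ccc1O | starting material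
6 | (4-bromo-2-methoxyphenoxy)(tert-butyl)dimethylsilane | COc1cc(Br)ccc1O[Si](C)(C)C(C)(C)C | intermediate
7 | [4-(tert-butyldimethylsilyloxy)-3-methoxyphenyl]lithium | COc1cc([Li])ccc1O[Si](C)(C)C(C)(C)C | intermediate
8 | [4-(tert-butyldimethylsilyloxy)-3-methoxyphenyl]titanium triisopropoxide | COc1cc(ccc1O[Si](C)(C)C(C)(C)C)[Ti](OC(C)C)(OC(C)C)OC(C)C | intermediate
9 | (3R,4S)-1,4-bis[4-(tert-butyldimethylsilyloxy)-3-methoxyphenyl]-4-hydroxy-2,3-dimethylbutan-1-one (C2 epimers) | CC(C)(C)[Si](C)(C)Oc1ccc([C@@H](O)[C@H](C)C(C)C(=O)c2ccc(O[Si](C)(C)C(C)(C)C)c(OC)c2)cc1OC | intermediate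
10 | (2S,3R)-2,5-bis[4-(tert-butyldimethylsilyloxy)-3-methoxyphenyl]-3,4-dimethyl-2,3-dihydrofuran | CC(C)(C)[Si](C)(C)Oc1ccc([C@H]2OC(c3ccc(O[Si](C)(C)C(C)(C)C)c(OC)c3)=C(C)[C@H]2C)cc1OC | intermediate
11 | (3R,4R,5S)-2,5-bis[4-(tert-butyldimethylsilyloxy)-3-methoxyphenyl]-2-methoxy-3,4-dimethyloxolane (anomers) | CC(C)(C)[Si](C)(C)Oc1ccc([C@H]2OC(OC)(c3ccc(O[Si](C)(C)C(C)(C)C)c(OC)c3)[C@H](C)[C@H]2C)cc1OC | intermediate
12 | (3R,4R,5S)-2,5-bis[4-(tert-butyldimethylsilyloxy)-3-methoxyphenyl]-3,4-dimethyl-4,5-dihydro-3H-furan-1-ium | CC(C)(C)[Si](C)(C)Oc1ccc([C@H]2[O+]=C(c3ccc(O[Si](C)(C)C(C)(C)C)c(OC)c3)[C@H](C)[C@H]2C)cc1OC | intermediate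
13 | (2S,3R,4R,5R)-2,5-bis[4-(tert-butyldimethylsilyloxy)-3-methoxyphenyl]-3,4-dimethyloxolane | CC(C)(C)[Si](C)(C)Oc1ccc([C@H]2O[C@@H](c3ccc(O[Si](C)(C)C(C)(C)C)c(OC)c3)[C@H](C)[C@H]2C)cc1OC | intermediate
14 | methyl (2R)-2-hydroxypropanoate | C[C@@H](O)C(=O)OC | starting material
15 | 4-bromo-1,2-dimethoxybenzene | COc1ccc(Br)cc1OC | starting material
16 | (2R)-2-hydroxy-N-methoxy-N-methylpropanamide (present as its magnesium alkoxide) | C[C@@H](O)C(=O)N(C)OC | intermediate
17 | (3,4-dimethoxyphenyl)magnesium bromide | COc1ccc([Mg]Br)cc1OC | intermediate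
18 | (2R)-1-(3,4-dimethoxyphenyl)-2-hydroxypropan-1-one | C[C@@H](O)C(=O)c1ccc(OC)c(OC)c1 | intermediate
19 | (2R)-1-(3,4-dimethoxyphenyl)-1-oxopropan-2-yl 4-methylbenzenesulfonate | C[C@@H](OS(=O)(=O)c1ccc(C)cc1)C(=O)c1ccc(OC)c(OC)c1 | intermediate
20 | bis(tetrabutylammonium) 4,4′-[(2S,3R,4R,5R)-3,4-dimethyloxolane-2,5-diyl]bis(2-methoxyphenolate) | [O-]c1ccc([C@H]2O[C@@H](c3ccc([O-])c(OC)c3)[C@H](C)[C@H]2C)cc1OC.CCCC[N+](CCCC)(CCCC)CCCC.CCCC[N+](CCCC)(CCCC)CCCC | intermediate
21 | (2S,2′S)-2,2′-{[(2S,3R,4R,5R)-3,4-dimethyloxolane-2,5-diyl]bis[(2-methoxy-4,1-phenylene)oxy]}bis[1-(3,4-dimethoxyphenyl)propan-1-one] | COc1ccc(C(=O)[C@H](C)Oc2ccc([C@H]3O[C@@H](c4ccc(O[C@@H](C)C(=O)c5ccc(OC)c(OC)c5)c(OC)c4)[C@H](C)[C@H]3C)cc2OC)cc1OC | intermediate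
22 | CNP0116650.13 | COc1ccc([C@@H](O)[C@H](C)Oc2ccc([C@H]3O[C@@H](c4ccc(O[C@@H](C)[C@H](O)c5ccc(OC)c(OC)c5)c(OC)c4)[C@H](C)[C@H]3C)cc2OC)cc1OC | target

**Totals**
Total step count: 9.
Longest linear sequence: 6 steps (steps 1, 2, 4, 5, 8, 9; 1 → 2 → 4 → 9 → 13 → 21 → 22).

**Three steps most likely to fail**

**Step 2.** Tetravalent cerium may oxidise the electron-rich enolsilane or arene directly, giving homodimer or nitrate ester. The hindered β-methyl terminus may also trap the radical cation too slowly.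
The fallback sets out from 2 and comes back at 4. Compound 2 is treated with N-bromosuccinimide (THF, 0 °C) to give racemic 2-bromo-1-[4-(tert-butyldimethylsilyloxy)-3-methoxyphenyl]propan-1-one F1. F1 is then coupled with 3 by photoredox organocatalysis [Ru(bpy)3Cl2 0.5 mol %, (2R,5S)-2-tert-butyl-3,5-dimethylimidazolidin-4-one triflate 20 mol %, 2,6-lutidine, DMF, visible light, 23 °C]. Here the electrophilic α-keto radical is made reductively from the C–Br bond and adds to the open Si face of the closed-shell enamine. No stoichiometric oxidant ever meets the arene, and C8 is again R.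

**Step 5.** The acid stage may ionise the electron-rich benzylic C7–O bond and scramble C7. It may also stall at dihydrofuran 10, whose kinetic protonation would give the wrong C8′ epimer.
The fallback sets out from 9 and comes back at 13. The thermodynamic funnel is given up. The epimers of 9 are separated by chromatography into (2R,3R,4S)-1,4-bis[4-(tert-butyldimethylsilyloxy)-3-methoxyphenyl]-4-hydroxy-2,3-dimethylbutan-1-one F2 and its (2S,3R,4S) epimer F3. F3 is re-equilibrated through its enolate (DBU 0.3 equiv, PhMe, 40 °C) and recycled; base cannot touch C7. F2 is reduced directly, without any protic acid stage, with Et3SiH and BF3·OEt2 (CH2Cl2, −78 °C) through 12.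

**Step 8.** The basic phenoxide may partly racemise 19 or 21, fluoride may attack 19, and the alkylation may stop at the mono-ether.
The fallback sets out from 13 and comes back at 21.
- Compound 13 is desilylated (Bu4NF, THF, then aq NH4Cl) and isolated as 4,4′-[(2S,3R,4R,5R)-3,4-dimethyloxolane-2,5-diyl]bis(2-methoxyphenol) F4.
- A double Mitsunobu reaction with 14 (PPh3, DIAD, THF, 0 °C) proceeds with inversion under base-free conditions. It gives dimethyl (2S,2′S)-2,2′-{[(2S,3R,4R,5R)-3,4-dimethyloxolane-2,5-diyl]bis[(2-methoxy-4,1-phenylene)oxy]}dipropanoate F5.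
- MeNH(OMe)·HCl with iPrMgCl converts F5 into the corresponding bis(N-methoxy-N-methylamide) F6.
- Grignard reagent 17 then adds twice to give 21.

**Further compounds**
F1 | step 2 | 2-bromo-1-[4-(tert-butyldimethylsilyloxy)-3-methoxyphenyl]propan-1-one (racemic) | CC(Br)C(=O)c1ccc(O[Si](C)(C)C(C)(C)C)c(OC)c1
F2 | step 5 | (2R,3R,4S)-1,4-bis[4-(tert-butyldimethylsilyloxy)-3-methoxyphenyl]-4-hydroxy-2,3-dimethylbutan-1-one | CC(C)(C)[Si](C)(C)Oc1ccc([C@@H](O)[C@H](C)[C@@H](C)C(=O)c2ccc(O[Si](C)(C)C(C)(C)C)c(OC)c2)cc1OC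
F3 | step 5 | (2S,3R,4S)-1,4-bis[4-(tert-butyldimethylsilyloxy)-3-methoxyphenyl]-4-hydroxy-2,3-dimethylbutan-1-one | CC(C)(C)[Si](C)(C)Oc1ccc([C@@H](O)[C@H](C)[C@H](C)C(=O)c2ccc(O[Si](C)(C)C(C)(C)C)c(OC)c2)cc1OC
F4 | step 8 | 4,4′-[(2S,3R,4R,5R)-3,4-dimethyloxolane-2,5-diyl]bis(2-methoxyphenol) | Oc1ccc([C@H]2O[C@@H](c3ccc(O)c(OC)c3)[C@H](C)[C@H]2C)cc1OC
F5 | step 8 | dimethyl (2S,2′S)-2,2′-{[(2S,3R,4R,5R)-3,4-dimethyloxolane-2,5-diyl]bis[(2-methoxy-4,1-phenylene)oxy]}dipropanoate | COC(=O)[C@H](C)Oc1ccc([C@H]2O[C@@H](c3ccc(O[C@@H](C)C(=O)OC)c(OC)c3)[C@H](C)[C@H]2C)cc1OC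
F6 | step 8 | (2S,2′S)-2,2′-{[(2S,3R,4R,5R)-3,4-dimethyloxolane-2,5-diyl]bis[(2-methoxy-4,1-phenylene)oxy]}bis(N-methoxy-N-methylpropanamide) | CON(C)C(=O)[C@H](C)Oc1ccc([C@H]2O[C@@H](c3ccc(O[C@@H](C)C(=O)N(C)OC)c(OC)c3)[C@H](C)[C@H]2C)cc1OC
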